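## Retrosynthetic overview

1. Target ⇐ Shi epoxidation of the C3=C4 E-alkene as the last step (oxirane formed last), after acetylation of a macrocyclic 7,13-diol.
2. 14-Membered carbocycle ⇐ intramolecular Nozaki–Hiyama–Kishi coupling of a C7 aldehyde with a C8 alkenyl iodide (ring formed second; sets C7).
3. cis-Fused α-methylene-γ-lactone ⇐ indium Barbier coupling (C1–C14 bond) of a (Z)-2-(bromomethyl)enoate, fragment A (C1–C7), with an α-hydroxy aldehyde, fragment B (C8–C14) (ring formed first; sets C1 and C14).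
4. Fragment A ⇐ TBS-protected pent-4-yn-1-ol: carboalumination/oxirane opening (E-alkene), oxidation, α-acrylate addition, SN2′ bromination.
5. Fragment B ⇐ (S)-citronellal (C12): proline α-aminoxylation (C13), ozonolysis, acetylide alkylation, Markovnikov hydroiodination.

Numbering (cembrane type): C1 is the ring carbon bearing C15(=C17H2)–C16(=O); C14 bears the lactone oxygen; C4 bears methyl C18; C7 OAc; C8(=C19H2); C12 bears methyl C20; C13 OAc.

Assumption: the (R)-sulfonamide–oxazoline ligand is taken to give the 7S carbinol in step 14 (its enantiomer is used if the sense is opposite), and the D-fructose-derived Shi ketone is taken to give the (3R,4R)-oxirane in step 16.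

## Route

Step 1
Reactants: 1 tert-butyl(dimethyl)(pent-4-yn-1-yloxy)silane
Product: 4 (3E)-7-{[tert-butyl(dimethyl)silyl]oxy}-4-methylhept-3-en-1-ol, via alkenylalane 2 (not isolated), via lithium alanate 3 (not isolated)
Conditions: Me3Al, (C5H5)2ZrCl2 (25 mol %), CH2Cl2, 0 °C → rt; then n-BuLi, THF/hexane, −78 °C; then ethylene oxide, −78 → 0 °C
Reagents that add atoms: trimethylaluminium, C[Al](C)C; ethylene oxide, C1CO1
Why: Zirconium-catalysed Negishi carboalumination adds methyl and aluminium syn across the terminal alkyne (methyl to the internal carbon), and the derived alanate opens the oxirane with retention, which fixes the E geometry of the C3=C4 alkene.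

Step 2
Reactants: 4 (3E)-7-{[tert-butyl(dimethyl)silyl]oxy}-4-methylhept-3-en-1-ol
Product: 5 (3E)-7-{[tert-butyl(dimethyl)silyl]oxy}-4-methylhept-3-enal
Conditions: Dess–Martin periodinane, pyridine, CH2Cl2, 0 °C; used crude
Reagents that add atoms: none
Why: Dess–Martin oxidation under buffered, non-basic conditions gives the β,γ-unsaturated aldehyde without moving the double bond into conjugation.

Step 3
Reactants: 5 (3E)-7-{[tert-butyl(dimethyl)silyl]oxy}-4-methylhept-3-enal
Product: 6 methyl (5E)-9-{[tert-butyl(dimethyl)silyl]oxy}-3-hydroxy-6-methyl-2-methylidenenon-5-enoate (racemic at C3)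
Conditions: i-Bu2AlH, N-methylmorpholine N-oxide, methyl propiolate, THF, 0 °C; then 5, 0 °C → rt
Reagents that add atoms: methyl propiolate, C#CC(=O)OC
Why: Hydroalumination of the propiolate gives an α-aluminoacrylate whose 1,2-addition to the aldehyde (vinylalumination) gives the Morita–Baylis–Hillman-type adduct; the new carbinol centre is racemic and becomes sp2 in step 4.

Step 4
Reactants: 6 methyl (5E)-9-{[tert-butyl(dimethyl)silyl]oxy}-3-hydroxy-6-methyl-2-methylidenenon-5-enoate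
Product: 7 methyl (2Z,5E)-2-(bromomethyl)-9-{[tert-butyl(dimethyl)silyl]oxy}-6-methylnona-2,5-dienoate
Conditions: NBS, Me2S, CH2Cl2, 0 °C; then 6, 0 °C → rt
Reagents that add atoms: N-bromosuccinimide, O=C1CCC(=O)N1Br
Why: Corey–Kim activation of the hydroxyl followed by SN2′ attack of bromide gives the thermodynamically preferred (Z)-2-(bromomethyl)enoate, and the preformed sulfonium reagent does not touch the trisubstituted alkene.

Step 5
Reactants: 8 (3S)-3,7-dimethyloct-6-enal [(S)-citronellal]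
Product: 11 (2R,3S)-3,7-dimethyloct-6-ene-1,2-diol, via aminoxy aldehyde 9 (not isolated), via aminoxy alcohol 10 (not isolated)
Conditions: L-proline (20 mol %), PhNO, DMSO, rt; then NaBH4, EtOH, 0 °C; then Zn, AcOH, rt
Reagents that add atoms: nitrosobenzene, O=Nc1ccccc1
Why: Proline-catalysed α-aminoxylation (enamine attack on the oxygen of PhNO, catalyst-controlled) sets C13 as R, and carbonyl reduction followed by reductive N–O cleavage gives the diol.

Step 6
Reactants: 11 (2R,3S)-3,7-dimethyloct-6-ene-1,2-diol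
Product: 12 (4R)-2,2-dimethyl-4-[(2S)-6-methylhept-5-en-2-yl]-1,3-dioxolane
Conditions: Me2C(OMe)2, PPTS (cat.), CH2Cl2, rt
Reagents that add atoms: 2,2-dimethoxypropane, COC(C)(C)OC
Why: Acid-catalysed transketalisation protects the 1,2-diol as its acetonide.

Step 7
Reactants: 12 (4R)-2,2-dimethyl-4-[(2S)-6-methylhept-5-en-2-yl]-1,3-dioxolane
Product: 14 (4S)-4-[(4R)-2,2-dimethyl-1,3-dioxolan-4-yl]pentan-1-ol, via ozonide 13 (not isolated)
Conditions: O3, CH2Cl2, −78 °C; then NaBH4, MeOH, −78 → 0 °C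
Reagents that add atoms: ozone, [O-][O+]=O
Why: Ozonolysis of the only alkene and reductive work-up of the ozonide give the primary alcohol at C9.

Step 8
Reactants: 14 (4S)-4-[(4R)-2,2-dimethyl-1,3-dioxolan-4-yl]pentan-1-ol
Product: 15 (4R)-4-[(2S)-5-iodopentan-2-yl]-2,2-dimethyl-1,3-dioxolane
Conditions: I2, PPh3, imidazole, CH2Cl2, 0 °C → rt
Reagents that add atoms: iodine, II
Why: Appel-type iodination converts the primary alcohol into the iodide by SN2 displacement of the alkoxyphosphonium ion.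

Step 9
Reactants: 15 (4R)-4-[(2S)-5-iodopentan-2-yl]-2,2-dimethyl-1,3-dioxolane
Product: 16 (4R)-4-[(2S)-hept-6-yn-2-yl]-2,2-dimethyl-1,3-dioxolane
Conditions: LiC≡CH·H2NCH2CH2NH2, DMSO, rt
Reagents that add atoms: lithium acetylide–ethylenediamine complex, [Li+].[C-]#C.NCCN
Why: SN2 alkylation of lithium acetylide by the unhindered primary iodide brings in C8 and C19.

Step 10
Reactants: 16 (4R)-4-[(2S)-hept-6-yn-2-yl]-2,2-dimethyl-1,3-dioxolane
Product: 19 (2R,3S)-7-iodo-3-methyloct-7-ene-1,2-diol, via alkenylalane 17 (not isolated), via iodoalkene acetonide 18 (not isolated)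
Conditions: NiCl2(dppp) (3 mol %), i-Bu2AlH, THF, 0 °C → rt; then NIS, 0 °C; then 2 M HCl, THF, rt
Reagents that add atoms: N-iodosuccinimide, O=C1CCC(=O)N1I
Why: Nickel-catalysed Markovnikov hydroalumination puts aluminium on the internal alkyne carbon, iodinolysis gives the 2-iodo-1-alkene, and the extended acidic work-up hydrolyses the acetonide.

Step 11
Reactants: 19 (2R,3S)-7-iodo-3-methyloct-7-ene-1,2-diol
Product: 20 (2R,3S)-2-hydroxy-7-iodo-3-methyloct-7-enal
Conditions: TEMPO (10 mol %), PhI(OAc)2, CH2Cl2, 0 °C → rt; crude used at once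
Reagents that add atoms: none
Why: Oxoammonium (TEMPO) oxidation is selective for the primary hydroxyl over the secondary one and gives the α-hydroxy aldehyde without touching the C13 centre.

Step 12
Reactants: 7 methyl (2Z,5E)-2-(bromomethyl)-9-{[tert-butyl(dimethyl)silyl]oxy}-6-methylnona-2,5-dienoate; 20 (2R,3S)-2-hydroxy-7-iodo-3-methyloct-7-enal
Product: 24 (4S,5R)-5-[(1R,2S)-1-hydroxy-6-iodo-2-methylhept-6-en-1-yl]-4-[(2E)-6-hydroxy-3-methylhex-2-en-1-yl]-3-methylideneoxolan-2-one, via allylindium 21 (not isolated), via hydroxy ester 22 (not isolated), via silyl lactone 23 (not isolated)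
Conditions: indium powder, THF/H2O (1:1), rt; then 2 M HCl to pH 1, rt
Reagents that add atoms: none
Why: In this aqueous indium Barbier allylation the free α-hydroxyl chelates the metal (13,14-syn, C14 R) and the Z-allylindium reacts at its γ-carbon through a chair transition state (C1 S, cis to C14), after which acid closes the α-methylene-γ-lactone and cleaves the primary silyl ether.

Step 13
Reactants: 24 (4S,5R)-5-[(1R,2S)-1-hydroxy-6-iodo-2-methylhept-6-en-1-yl]-4-[(2E)-6-hydroxy-3-methylhex-2-en-1-yl]-3-methylideneoxolan-2-one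
Product: 25 (4E)-6-{(2R,3S)-2-[(1R,2S)-1-hydroxy-6-iodo-2-methylhept-6-en-1-yl]-4-methylidene-5-oxooxolan-3-yl}-4-methylhex-4-enal
Conditions: TEMPO (10 mol %), PhI(OAc)2, CH2Cl2, rt
Reagents that add atoms: none
Why: Oxoammonium oxidation converts only the primary alcohol into the aldehyde and leaves the hindered secondary C13 hydroxyl, the alkenyl iodide and the lactone untouched.

Step 14
Reactants: 25 (4E)-6-{(2R,3S)-2-[(1R,2S)-1-hydroxy-6-iodo-2-methylhept-6-en-1-yl]-4-methylidene-5-oxooxolan-3-yl}-4-methylhex-4-enal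
Product: 27 (1S,3E,7S,12S,13R,14R)-7,13-dihydroxycembra-3,8(19),15(17)-trien-16,14-olide (macrocyclic diol), via alkenylchromium 26 (not isolated)
Conditions: CrCl2, (R)-N-[2-(4-isopropyl-4,5-dihydrooxazol-2-yl)-6-methylphenyl]methanesulfonamide, Et3N, NiCl2 (10 mol %), THF, rt, slow addition to 2 mM
Reagents that add atoms: none
Why: In this intramolecular Nozaki–Hiyama–Kishi reaction the C–I bond adds to zerovalent nickel, the alkenyl group passes to chromium and adds to the aldehyde at high dilution to close the 14-membered ring, with the chiral sulfonamide ligand on chromium controlling the new C7 centre (S).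

Step 15
Reactants: 27 (1S,3E,7S,12S,13R,14R)-7,13-dihydroxycembra-3,8(19),15(17)-trien-16,14-olide
Product: 28 (1S,3E,7S,12S,13R,14R)-7,13-diacetoxycembra-3,8(19),15(17)-trien-16,14-olide
Conditions: Ac2O, DMAP, pyridine, CH2Cl2, 0 °C → rt
Reagents that add atoms: acetic anhydride, CC(=O)OC(C)=O
Why: DMAP-catalysed acylation esterifies both secondary hydroxyls and so removes the free C7 hydroxyl before the oxirane is made.

Step 16
Reactants: 28 (1S,3E,7S,12S,13R,14R)-7,13-diacetoxycembra-3,8(19),15(17)-trien-16,14-olide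
Product: 29 (1S,3R,4R,7S,12S,13R,14R)-7,13-diacetoxy-3,4-epoxycembra-8(19),15(17)-dien-16,14-olide (CNP0323853.2)
Conditions: 1,2:4,5-di-O-isopropylidene-β-D-erythro-2,3-hexodiulo-2,6-pyranose (Shi ketone, 30 mol %), Oxone (2KHSO5·KHSO4·K2SO4), K2CO3, Bu4NHSO4, MeCN/CH2(OMe)2/aq. Na2B4O7 buffer, 0 °C
Reagents that add atoms: potassium peroxymonosulfate (KHSO5 of Oxone), [K+].[O-]S(=O)(=O)OO
Why: In this Shi asymmetric epoxidation the chiral dioxirane oxidises only the electron-rich trisubstituted E-alkene (the α-methylene lactone and the 1,1-disubstituted alkene next to the acetate are deactivated) and reagent control through the spiro transition state gives the (3R,4R)-oxirane.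

## Compound list

1 | tert-butyl(dimethyl)(pent-4-yn-1-yloxy)silane | C#CCCCO[Si](C)(C)C(C)(C)C | starting material
2 | dimethyl[(1E)-5-{[tert-butyl(dimethyl)silyl]oxy}-2-methylpent-1-en-1-yl]alane | C[Al](C)/C=C(\C)CCCO[Si](C)(C)C(C)(C)C | intermediate
3 | lithium butyl(dimethyl)[(1E)-5-{[tert-butyl(dimethyl)silyl]oxy}-2-methylpent-1-en-1-yl]alanate | [Li+].CCCC[Al-](C)(C)/C=C(\C)CCCO[Si](C)(C)C(C)(C)C | intermediate
4 | (3E)-7-{[tert-butyl(dimethyl)silyl]oxy}-4-methylhept-3-en-1-ol | OCC/C=C(\C)CCCO[Si](C)(C)C(C)(C)C | intermediate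
5 | (3E)-7-{[tert-butyl(dimethyl)silyl]oxy}-4-methylhept-3-enal | O=CC/C=C(\C)CCCO[Si](C)(C)C(C)(C)C | intermediate
6 | methyl (5E)-9-{[tert-butyl(dimethyl)silyl]oxy}-3-hydroxy-6-methyl-2-methylidenenon-5-enoate (racemic at C3) | C=C(C(=O)OC)C(O)C/C=C(\C)CCCO[Si](C)(C)C(C)(C)C | intermediate
7 | methyl (2Z,5E)-2-(bromomethyl)-9-{[tert-butyl(dimethyl)silyl]oxy}-6-methylnona-2,5-dienoate | COC(=O)/C(CBr)=C/C/C=C(\C)CCCO[Si](C)(C)C(C)(C)C | intermediate
8 | (3S)-3,7-dimethyloct-6-enal, (S)-citronellal | CC(C)=CCC[C@H](C)CC=O | starting material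
9 | (2R,3S)-2-(anilinooxy)-3,7-dimethyloct-6-enal | CC(C)=CCC[C@H](C)[C@@H](ONc1ccccc1)C=O | intermediate
10 | (2R,3S)-2-(anilinooxy)-3,7-dimethyloct-6-en-1-ol | CC(C)=CCC[C@H](C)[C@@H](ONc1ccccc1)CO | intermediate
11 | (2R,3S)-3,7-dimethyloct-6-ene-1,2-diol | CC(C)=CCC[C@H](C)[C@@H](O)CO | intermediate
12 | (4R)-2,2-dimethyl-4-[(2S)-6-methylhept-5-en-2-yl]-1,3-dioxolane | CC(C)=CCC[C@H](C)[C@@H]1COC(C)(C)O1 | intermediate
13 | 5-{(3S)-3-[(4R)-2,2-dimethyl-1,3-dioxolan-4-yl]butyl}-3,3-dimethyl-1,2,4-trioxolane (ozonide, both C5 epimers) | CC1(C)OOC(CC[C@H](C)[C@@H]2COC(C)(C)O2)O1 | intermediate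
14 | (4S)-4-[(4R)-2,2-dimethyl-1,3-dioxolan-4-yl]pentan-1-ol | OCCC[C@H](C)[C@@H]1COC(C)(C)O1 | intermediate
15 | (4R)-4-[(2S)-5-iodopentan-2-yl]-2,2-dimethyl-1,3-dioxolane | ICCC[C@H](C)[C@@H]1COC(C)(C)O1 | intermediate
16 | (4R)-4-[(2S)-hept-6-yn-2-yl]-2,2-dimethyl-1,3-dioxolane | C#CCCC[C@H](C)[C@@H]1COC(C)(C)O1 | intermediate
17 | {(6S)-6-[(4R)-2,2-dimethyl-1,3-dioxolan-4-yl]hept-1-en-2-yl}bis(2-methylpropyl)alane | C=C([Al](CC(C)C)CC(C)C)CCC[C@H](C)[C@@H]1COC(C)(C)O1 | intermediate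
18 | (4R)-4-[(2S)-6-iodohept-6-en-2-yl]-2,2-dimethyl-1,3-dioxolane | C=C(I)CCC[C@H](C)[C@@H]1COC(C)(C)O1 | intermediate
19 | (2R,3S)-7-iodo-3-methyloct-7-ene-1,2-diol | C=C(I)CCC[C@H](C)[C@@H](O)CO | intermediate
20 | (2R,3S)-2-hydroxy-7-iodo-3-methyloct-7-enal | C=C(I)CCC[C@H](C)[C@@H](O)C=O | intermediate
21 | [(2Z,5E)-9-{[tert-butyl(dimethyl)silyl]oxy}-2-(methoxycarbonyl)-6-methylnona-2,5-dien-1-yl]indium dibromide | COC(=O)/C(C[In](Br)Br)=C/C/C=C(\C)CCCO[Si](C)(C)C(C)(C)C | intermediate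
22 | methyl (3S,4R,5R,6S)-3-[(2E)-6-{[tert-butyl(dimethyl)silyl]oxy}-3-methylhex-2-en-1-yl]-4,5-dihydroxy-10-iodo-6-methyl-2-methylideneundec-10-enoate | C=C(I)CCC[C@H](C)[C@@H](O)[C@H](O)[C@@H](C/C=C(\C)CCCO[Si](C)(C)C(C)(C)C)C(=C)C(=O)OC | intermediate
23 | (4S,5R)-4-[(2E)-6-{[tert-butyl(dimethyl)silyl]oxy}-3-methylhex-2-en-1-yl]-5-[(1R,2S)-1-hydroxy-6-iodo-2-methylhept-6-en-1-yl]-3-methylideneoxolan-2-one | C=C(I)CCC[C@H](C)[C@@H](O)[C@@H]1OC(=O)C(=C)[C@@H]1C/C=C(\C)CCCO[Si](C)(C)C(C)(C)C | intermediate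
24 | (4S,5R)-5-[(1R,2S)-1-hydroxy-6-iodo-2-methylhept-6-en-1-yl]-4-[(2E)-6-hydroxy-3-methylhex-2-en-1-yl]-3-methylideneoxolan-2-one | C=C(I)CCC[C@H](C)[C@@H](O)[C@@H]1OC(=O)C(=C)[C@@H]1C/C=C(\C)CCCO | intermediate
25 | (4E)-6-{(2R,3S)-2-[(1R,2S)-1-hydroxy-6-iodo-2-methylhept-6-en-1-yl]-4-methylidene-5-oxooxolan-3-yl}-4-methylhex-4-enal | C=C(I)CCC[C@H](C)[C@@H](O)[C@@H]1OC(=O)C(=C)[C@@H]1C/C=C(\C)CCC=O | intermediate
26 | dichloro(alkenyl)chromium species of 25 (CrCl2 on C8 in place of iodine; trivalent chromium) | C=C([Cr](Cl)Cl)CCC[C@H](C)[C@@H](O)[C@@H]1OC(=O)C(=C)[C@@H]1C/C=C(\C)CCC=O | intermediate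
27 | (1S,3E,7S,12S,13R,14R)-7,13-dihydroxycembra-3,8(19),15(17)-trien-16,14-olide | C=C1CCC[C@H](C)[C@@H](O)[C@@H]2OC(=O)C(=C)[C@@H]2C/C=C(\C)CC[C@@H]1O | intermediate
28 | (1S,3E,7S,12S,13R,14R)-7,13-diacetoxycembra-3,8(19),15(17)-trien-16,14-olide | C=C1CCC[C@H](C)[C@@H](OC(C)=O)[C@@H]2OC(=O)C(=C)[C@@H]2C/C=C(\C)CC[C@@H]1OC(C)=O | intermediate
29 | (1S,3R,4R,7S,12S,13R,14R)-7,13-diacetoxy-3,4-epoxycembra-8(19),15(17)-dien-16,14-olide (CNP0323853.2) | C=C1CCC[C@H](C)[C@@H](OC(C)=O)[C@@H]2OC(=O)C(=C)[C@@H]2C[C@H]2O[C@]2(C)CC[C@@H]1OC(C)=O | target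

## Step count and risks

Total step count: 16. Longest linear sequence: 12 steps (steps 5–16, from 8 to 29); the other branch is 4 steps (1 to 7).

**Step 11 (selective oxidation to the free α-hydroxy aldehyde 20).** The risks are over-oxidation, glycol cleavage and dimerisation of 20.

**Step 14 (macrocyclic Nozaki–Hiyama–Kishi closure).** The risks are the yield at high dilution and the C7 selectivity. The fallback sets out from 25 and comes back at 27. Aldehyde 25 is cyclised without the chiral ligand (CrCl2, NiCl2 cat., DMSO, 2 mM) to the C7-epimeric diol mixture F1. MnO2 oxidises only the allylic C7 hydroxyl to the macrocyclic enone F2. Corey–Bakshi–Shibata reduction with the (R)-methyl oxazaborolidine and catecholborane at −78 °C, where the 2-substituted vinyl group acts as the large group, gives the 7S alcohol 27 under reagent control.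

**Step 16 (late Shi epoxidation).** The risks are that the ring conformation overrides the reagent and that the basic medium harms the esters. The fallback sets out from 28 and comes back at 29. NBS in aqueous THF converts 28 into the bromohydrin F3 (bromonium on the exposed face, water at the tertiary C4, anti addition). DBU in CH2Cl2 then closes the oxirane by displacing bromide with inversion at C3. The oxygen therefore ends on the face opposite to the one an electrophilic oxidant attacks, which is what is needed if direct epoxidation gives mainly the 3S,4S isomer.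

## Further compounds

F1 | step 14 | (1S,3E,12S,13R,14R)-7,13-dihydroxycembra-3,8(19),15(17)-trien-16,14-olide (both C7 epimers) | C=C1CCC[C@H](C)[C@@H](O)[C@@H]2OC(=O)C(=C)[C@@H]2C/C=C(\C)CCC1O
F2 | step 14 | (1S,3E,12S,13R,14R)-13-hydroxy-7-oxocembra-3,8(19),15(17)-trien-16,14-olide | C=C1CCC[C@H](C)[C@@H](O)[C@@H]2OC(=O)C(=C)[C@@H]2C/C=C(\C)CCC1=O
F3 | step 16 | (1S,3S,4R,7S,12S,13R,14R)-7,13-diacetoxy-3-bromo-4-hydroxycembra-8(19),15(17)-dien-16,14-olide | C=C1CCC[C@H](C)[C@@H](OC(C)=O)[C@@H]2OC(=O)C(=C)[C@@H]2C[C@H](Br)[C@](C)(O)CC[C@@H]1OC(C)=O
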